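The only stereocentre, the carbinol carbon C2 of the side chain, is disconnected at both of its C–C bonds (C1 is the benzylic CH2 on the phloroglucinol ring, C3 the alkene carbon carrying the exocyclic CH2). Because C1 and C3 can each be delivered as a carbanion, C2 is inserted between them as the carbon of dichloromethyllithium on boron. The precursor is the (R,R)-1,2-dicyclohexylethane-1,2-diol (DICHED) ester of 2,4,6-tris(methoxymethoxy)benzylboronic acid, still without the benzoyl group. In one telescoped operation, chain extension to an α-chloro boronate and chloride displacement by a Shapiro-derived 6-methylhepta-1,5-dien-2-yllithium form C1–C2 and C2–C3 and fix C2 as a C–B bond, later oxidised with retention; no ring is closed.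

Key step: step 5

Remark on the chemistry: (R,R)-DICHED boronates are taken to give (1S)-1-chloroalkyl boronates with LiCHCl2/ZnCl2 (priorities Cl > C > B); inversion in the second migration and retention in the oxidation then lead to the R carbinol, so the (R,R)-diol is the correct auxiliary enantiomer. Compounds 3, 4, 20 and 2,4,6-triisopropylbenzenesulfonohydrazide are taken as purchased.

Step 1
Reactants: 1 phloroglucinol (benzene-1,3,5-triol)
Product: 2 1,3,5-tris(methoxymethoxy)benzene
Conditions: NaH, MOMCl, DMF, 0 °C → rt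
Reagents that add atoms: chloromethyl methyl ether (MOMCl), COCCl
Why: Williamson-type O-alkylation, in which the phenoxides formed with NaH are alkylated at oxygen by the highly reactive α-chloro ether to give the tris-acetal that later directs ring lithiation.

Step 2
Reactants: 3 diisopropyl (bromomethyl)boronate; 4 (R,R)-1,2-dicyclohexylethane-1,2-diol
Product: 5 (4R,5R)-2-(bromomethyl)-4,5-dicyclohexyl-1,3,2-dioxaborolane
Conditions: Et2O, rt; then removal of i-PrOH under vacuum
Reagents that add atoms: none
Why: Boronic ester transesterification, in which the chelating 1,2-diol displaces both isopropoxy groups and removal of volatile propan-2-ol drives the exchange, the diol stereocentres being untouched.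

Step 3
Reactants: 2 1,3,5-tris(methoxymethoxy)benzene; 5 (4R,5R)-2-(bromomethyl)-4,5-dicyclohexyl-1,3,2-dioxaborolane
Product: 8 (4R,5R)-4,5-dicyclohexyl-2-{[2,4,6-tris(methoxymethoxy)phenyl]methyl}-1,3,2-dioxaborolane, via 2,4,6-tris(methoxymethoxy)phenyllithium 6 (not isolated), via lithium aryl(bromomethyl)borate 7 (not isolated)
Conditions: n-BuLi, THF, 0 °C; then 5 (1.1 equiv), −78 °C → rt
Reagents that add atoms: none
Why: Directed ortho-metalation at a ring CH flanked by two MOM ethers gives 6, which adds to boron (borate 7) and undergoes a 1,2-aryl shift with loss of bromide (Matteson-type homologation with a halomethylboronate), placing the CH2–B unit on the ring.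

Step 4
Reactants: 9 6-methylhept-5-en-2-one
Product: 10 N'-(6-methylhept-5-en-2-ylidene)-2,4,6-triisopropylbenzenesulfonohydrazide (trisylhydrazone, mainly E)
Conditions: TrisNHNH2, MeOH, HCl (cat.), rt
Reagents that add atoms: 2,4,6-triisopropylbenzenesulfonohydrazide, CC(C)c1cc(C(C)C)c(S(=O)(=O)NN)c(C(C)C)c1
Why: Acid-catalysed condensation of the methyl ketone with the sulfonyl hydrazide should give the crystalline hydrazone, mainly the E isomer with the NH group syn to the methyl group, as needed for the later Shapiro reaction.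

Step 5
Reactants: 8 (4R,5R)-4,5-dicyclohexyl-2-{[2,4,6-tris(methoxymethoxy)phenyl]methyl}-1,3,2-dioxaborolane; 11 dichloromethane; 10 trisylhydrazone of 6-methylhept-5-en-2-one
Product: 17 (4R,5R)-4,5-dicyclohexyl-2-{(2R)-7-methyl-3-methylidene-1-[2,4,6-tris(methoxymethoxy)phenyl]oct-6-en-2-yl}-1,3,2-dioxaborolane, via dichloromethyllithium 12 (not isolated), via lithium benzyl(dichloromethyl)borate 13 (not isolated), via (1S)-1-chloroalkyl boronate 14 (not isolated), via 6-methylhepta-1,5-dien-2-yllithium 15 (not isolated), via lithium alkenyl(1-chloroalkyl)borate 16 (not isolated)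
Conditions: 11, n-BuLi, THF, −100 °C; 8; ZnCl2, −100 °C → rt; pentane, filtration under Ar; THF, −78 °C, 15 (1.2 equiv) [from 10, n-BuLi (1.95 equiv per 10), THF, −78 → 0 °C]; → rt
Reagents that add atoms: none
Why: This is a Matteson homologation run twice on one boron atom: 12 adds to 8 to give borate 13, ZnCl2 triggers the 1,2-shift of the benzylic carbon C1 with loss of one chloride (C1–C2 bond, chloride 14), and after removal of the zinc and lithium salts the Shapiro-derived alkenyllithium 15 adds to boron (borate 16) and its sp2 carbon C3 migrates with expulsion of the second chloride (C2–C3 bond). The closest known reaction type is the chain extension of C2-symmetric diol boronic esters with LiCHCl2/ZnCl2 followed by displacement of the α-chloride by a Grignard or alkenyl-metal reagent; no ring is formed. The C2 stereocentre is controlled by the (R,R)-diol on boron, which selects the chloride that leaves in the zinc-assisted first shift and so gives the (1S)-chloride 14, and the second shift is stereospecific (invertive, anti to the C–Cl bond), leaving C2 as a C–B bond that maps onto the R alcohol. The step needs attack at boron in preference to deprotonation or other substitution: the arene carries only MOM ethers and no carbonyl group, ZnCl2 ties up free chloride so that 14 should not epimerise, salt removal keeps 15 from being diverted to an alkenylzinc species, and 10 is kept in slight excess over n-BuLi so that no butyl group is transferred. Product 17 is an α-substituted allylboronate, which should hold its configuration at or below room temperature in the absence of Lewis acid and is oxidised without delay.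

Step 6
Reactants: 17 (4R,5R)-4,5-dicyclohexyl-2-{(2R)-7-methyl-3-methylidene-1-[2,4,6-tris(methoxymethoxy)phenyl]oct-6-en-2-yl}-1,3,2-dioxaborolane
Product: 18 (2R)-7-methyl-3-methylidene-1-[2,4,6-tris(methoxymethoxy)phenyl]oct-6-en-2-ol
Conditions: H2O2 (30% aq.), NaOH (2 M aq.), THF, 0 °C → rt
Reagents that add atoms: hydrogen peroxide, OO
Why: Alkaline peroxide oxidation of the C–B bond, in which hydroperoxide adds to boron and C2 migrates from boron to oxygen with retention and without allylic transposition, so the configuration set in step 5 is carried into the R alcohol while diol 4 is released for recovery.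

Step 7
Reactants: 18 (2R)-7-methyl-3-methylidene-1-[2,4,6-tris(methoxymethoxy)phenyl]oct-6-en-2-ol
Product: 19 triethyl({(2R)-7-methyl-3-methylidene-1-[2,4,6-tris(methoxymethoxy)phenyl]oct-6-en-2-yl}oxy)silane
Conditions: TESCl, imidazole, CH2Cl2, 0 °C → rt
Reagents that add atoms: chlorotriethylsilane (TESCl), CC[Si](Cl)(CC)CC
Why: Standard imidazole-mediated silylation of the secondary allylic alcohol masks the acidic OH before the ring is lithiated, with no change at C2.

Step 8
Reactants: 19 triethyl({(2R)-7-methyl-3-methylidene-1-[2,4,6-tris(methoxymethoxy)phenyl]oct-6-en-2-yl}oxy)silane; 20 N-methoxy-N-methylbenzamide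
Product: 23 {2,4,6-tris(methoxymethoxy)-3-[(2R)-7-methyl-3-methylidene-2-(triethylsilyloxy)oct-6-en-1-yl]phenyl}(phenyl)methanone, via ring-lithiated silyl ether 21 (not isolated), via lithium hemiaminal alkoxide 22 (not isolated)
Conditions: n-BuLi (1.2 equiv), TMEDA, THF, −20 → 0 °C; then 20, −78 → 0 °C; H2O
Reagents that add atoms: none
Why: Directed ortho-metalation should occur at either of the two equivalent ring CH positions, each flanked by two MOM ethers, and aryllithium 21 acylates the Weinreb amide through the stable chelated adduct 22 (Weinreb ketone synthesis), which prevents over-addition.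

Step 9
Reactants: 23 {2,4,6-tris(methoxymethoxy)-3-[(2R)-7-methyl-3-methylidene-2-(triethylsilyloxy)oct-6-en-1-yl]phenyl}(phenyl)methanone
Product: 24 {2,4,6-trihydroxy-3-[(2R)-2-hydroxy-7-methyl-3-methylideneoct-6-en-1-yl]phenyl}(phenyl)methanone (target)
Conditions: HCl (ca. 2 M), MeOH, 0 °C → rt
Reagents that add atoms: none
Why: Acid-catalysed acetal exchange with methanol should remove the three aryl MOM groups (aided by the adjacent ketone) while the same medium solvolyses the triethylsilyl ether, no bond to C2 being broken so that the R configuration is kept.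

Compound list
1 | phloroglucinol (benzene-1,3,5-triol) | Oc1cc(O)cc(O)c1 | starting material
2 | 1,3,5-tris(methoxymethoxy)benzene | COCOc1cc(OCOC)cc(OCOC)c1 | intermediate
3 | diisopropyl (bromomethyl)boronate | CC(C)OB(CBr)OC(C)C | starting material
4 | (R,R)-1,2-dicyclohexylethane-1,2-diol, (R,R)-DICHED | O[C@H](C1CCCCC1)[C@H](O)C1CCCCC1 | starting material
5 | (4R,5R)-2-(bromomethyl)-4,5-dicyclohexyl-1,3,2-dioxaborolane | BrCB1O[C@H](C2CCCCC2)[C@@H](C2CCCCC2)O1 | intermediate
6 | 2,4,6-tris(methoxymethoxy)phenyllithium | [Li]c1c(OCOC)cc(OCOC)cc1OCOC | intermediate (not isolated)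
7 | lithium (4R,5R)-2-(bromomethyl)-4,5-dicyclohexyl-2-[2,4,6-tris(methoxymethoxy)phenyl]-1,3,2-dioxaborolan-2-uide | [Li+].BrC[B-]1(c2c(OCOC)cc(OCOC)cc2OCOC)O[C@H](C2CCCCC2)[C@@H](C2CCCCC2)O1 | intermediate (not isolated)
8 | (4R,5R)-4,5-dicyclohexyl-2-{[2,4,6-tris(methoxymethoxy)phenyl]methyl}-1,3,2-dioxaborolane | COCOc1cc(OCOC)c(CB2O[C@H](C3CCCCC3)[C@@H](C3CCCCC3)O2)c(OCOC)c1 | intermediate (precursor of the key step)
9 | 6-methylhept-5-en-2-one | CC(=O)CCC=C(C)C | starting material
10 | N'-(6-methylhept-5-en-2-ylidene)-2,4,6-triisopropylbenzenesulfonohydrazide (E shown) | C/C(CCC=C(C)C)=N\NS(=O)(=O)c1c(C(C)C)cc(C(C)C)cc1C(C)C | intermediate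
11 | dichloromethane | ClCCl | starting material
12 | dichloromethyllithium | [Li]C(Cl)Cl | intermediate (not isolated)
13 | lithium (4R,5R)-4,5-dicyclohexyl-2-(dichloromethyl)-2-{[2,4,6-tris(methoxymethoxy)phenyl]methyl}-1,3,2-dioxaborolan-2-uide | [Li+].ClC(Cl)[B-]1(Cc2c(OCOC)cc(OCOC)cc2OCOC)O[C@H](C2CCCCC2)[C@@H](C2CCCCC2)O1 | intermediate (not isolated)
14 | (4R,5R)-2-{(1S)-1-chloro-2-[2,4,6-tris(methoxymethoxy)phenyl]ethyl}-4,5-dicyclohexyl-1,3,2-dioxaborolane | Cl[C@H](Cc1c(OCOC)cc(OCOC)cc1OCOC)B1O[C@H](C2CCCCC2)[C@@H](C2CCCCC2)O1 | intermediate (not isolated)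
15 | 6-methylhepta-1,5-dien-2-yllithium | [Li]C(=C)CCC=C(C)C | intermediate (not isolated)
16 | lithium (4R,5R)-2-{(1S)-1-chloro-2-[2,4,6-tris(methoxymethoxy)phenyl]ethyl}-4,5-dicyclohexyl-2-(6-methylhepta-1,5-dien-2-yl)-1,3,2-dioxaborolan-2-uide | [Li+].C=C(CCC=C(C)C)[B-]1([C@H](Cl)Cc2c(OCOC)cc(OCOC)cc2OCOC)O[C@H](C2CCCCC2)[C@@H](C2CCCCC2)O1 | intermediate (not isolated)
17 | (4R,5R)-4,5-dicyclohexyl-2-{(2R)-7-methyl-3-methylidene-1-[2,4,6-tris(methoxymethoxy)phenyl]oct-6-en-2-yl}-1,3,2-dioxaborolane | C=C(CCC=C(C)C)[C@H](B1O[C@H](C2CCCCC2)[C@@H](C2CCCCC2)O1)Cc1c(OCOC)cc(OCOC)cc1OCOC | intermediate (product of the key step)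
18 | (2R)-7-methyl-3-methylidene-1-[2,4,6-tris(methoxymethoxy)phenyl]oct-6-en-2-ol | C=C(CCC=C(C)C)[C@H](O)Cc1c(OCOC)cc(OCOC)cc1OCOC | intermediate
19 | triethyl({(2R)-7-methyl-3-methylidene-1-[2,4,6-tris(methoxymethoxy)phenyl]oct-6-en-2-yl}oxy)silane | C=C(CCC=C(C)C)[C@H](O[Si](CC)(CC)CC)Cc1c(OCOC)cc(OCOC)cc1OCOC | intermediate
20 | N-methoxy-N-methylbenzamide | CON(C)C(=O)c1ccccc1 | starting material
21 | {2,4,6-tris(methoxymethoxy)-3-[(2R)-7-methyl-3-methylidene-2-(triethylsilyloxy)oct-6-en-1-yl]phenyl}lithium | C=C(CCC=C(C)C)[C@H](O[Si](CC)(CC)CC)Cc1c(OCOC)cc(OCOC)c([Li])c1OCOC | intermediate (not isolated)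
22 | lithium [methoxy(methyl)amino](phenyl){2,4,6-tris(methoxymethoxy)-3-[(2R)-7-methyl-3-methylidene-2-(triethylsilyloxy)oct-6-en-1-yl]phenyl}methanolate (mixture at the transient carbinol carbon) | [Li+].C=C(CCC=C(C)C)[C@H](O[Si](CC)(CC)CC)Cc1c(OCOC)cc(OCOC)c(C([O-])(N(C)OC)c2ccccc2)c1OCOC | intermediate (not isolated)
23 | {2,4,6-tris(methoxymethoxy)-3-[(2R)-7-methyl-3-methylidene-2-(triethylsilyloxy)oct-6-en-1-yl]phenyl}(phenyl)methanone | C=C(CCC=C(C)C)[C@H](O[Si](CC)(CC)CC)Cc1c(OCOC)cc(OCOC)c(C(=O)c2ccccc2)c1OCOC | intermediate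
24 | {2,4,6-trihydroxy-3-[(2R)-2-hydroxy-7-methyl-3-methylideneoct-6-en-1-yl]phenyl}(phenyl)methanone | C=C(CCC=C(C)C)[C@H](O)Cc1c(O)cc(O)c(C(=O)c2ccccc2)c1O | target

Total step count: 9. Longest linear sequence: 7 steps (steps 1, 3, 5, 6, 7, 8, 9; the boron branch 2, 3, 5–9 is equally long).

Steps most likely to fail

Step 5. What may go wrong: loss of configuration at C2 through chloride exchange in the α-chloro boronate before the second addition, proton transfer or incomplete borate formation with the hindered alkenyllithium, and 1,3-shift of boron in the allylic product. The fallback replaces the boron chemistry by carbonyl addition and catalytic asymmetric reduction; it sets out from 2 and comes back at 18. Aryllithium 6 (from 2 as in step 3) opens oxirane in THF (−78 °C → rt) to give 2-[2,4,6-tris(methoxymethoxy)phenyl]ethan-1-ol F1. Dess–Martin periodinane with NaHCO3 in CH2Cl2 gives [2,4,6-tris(methoxymethoxy)phenyl]acetaldehyde F2. Alkenyllithium 15 (from 10 as in step 5), transmetalated with anhydrous CeCl3 to suppress enolisation, adds at −78 °C to give racemic 7-methyl-3-methylidene-1-[2,4,6-tris(methoxymethoxy)phenyl]oct-6-en-2-ol F3. A second Dess–Martin oxidation gives 7-methyl-3-methylidene-1-[2,4,6-tris(methoxymethoxy)phenyl]oct-6-en-2-one F4. Corey–Bakshi–Shibata reduction with catalytic (3aS)-1-methyl-3,3-diphenyltetrahydro-1H,3H-pyrrolo[1,2-c][1,3,2]oxazaborole and catecholborane in toluene at −78 °C, with the branched alkenyl group as the large substituent, should deliver the R alcohol 18.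

Step 9. What may go wrong: acid-promoted ionisation of the allylic alcohol, or protonation of either alkene, followed by capture by an ortho phenol (ring closure) or by methanol, competing with acetal cleavage. The fallback unmasks the phenols without protic acid and removes the silyl ether separately; it sets out from 23 and comes back at 24. TMSOTf with 2,2'-bipyridyl in CH2Cl2 at 0 °C should convert the aryl MOM ethers into aryl trimethylsilyl ethers, which hydrolyse on aqueous work-up to give {2,4,6-trihydroxy-3-[(2R)-7-methyl-3-methylidene-2-(triethylsilyloxy)oct-6-en-1-yl]phenyl}(phenyl)methanone F5. Bu4NF buffered with AcOH in THF at 0 °C then removes the triethylsilyl group to give 24. Should the silyl ether already be lost in the first stage, 24 is reached directly.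

Step 3. What may go wrong: slow or incomplete 1,2-aryl shift in the hindered borate, a second addition of aryllithium to boron, or bromine–lithium exchange in place of addition to boron. The fallback reverses the polarity of the CH2 insertion; it sets out from 2 and 4 and comes back at 8. B(Oi-Pr)3 and diol 4, with removal of propan-2-ol, give (4R,5R)-4,5-dicyclohexyl-2-(propan-2-yloxy)-1,3,2-dioxaborolane F6. Aryllithium 6 (from 2) displaces isopropoxide from F6 (THF, −78 °C → rt) to give the arylboronic ester (4R,5R)-4,5-dicyclohexyl-2-[2,4,6-tris(methoxymethoxy)phenyl]-1,3,2-dioxaborolane F7. Chloromethyllithium generated in its presence (ICH2Cl, n-BuLi, THF, −78 °C → rt) adds to boron and the aryl group migrates with loss of chloride (Matteson homologation) to give 8.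

Further compounds
F1 | step 5 | 2-[2,4,6-tris(methoxymethoxy)phenyl]ethan-1-ol | OCCc1c(OCOC)cc(OCOC)cc1OCOC
F2 | step 5 | [2,4,6-tris(methoxymethoxy)phenyl]acetaldehyde | O=CCc1c(OCOC)cc(OCOC)cc1OCOC
F3 | step 5 | racemic 7-methyl-3-methylidene-1-[2,4,6-tris(methoxymethoxy)phenyl]oct-6-en-2-ol | C=C(CCC=C(C)C)C(O)Cc1c(OCOC)cc(OCOC)cc1OCOC
F4 | step 5 | 7-methyl-3-methylidene-1-[2,4,6-tris(methoxymethoxy)phenyl]oct-6-en-2-one | C=C(CCC=C(C)C)C(=O)Cc1c(OCOC)cc(OCOC)cc1OCOC
F5 | step 9 | {2,4,6-trihydroxy-3-[(2R)-7-methyl-3-methylidene-2-(triethylsilyloxy)oct-6-en-1-yl]phenyl}(phenyl)methanone | C=C(CCC=C(C)C)[C@H](O[Si](CC)(CC)CC)Cc1c(O)cc(O)c(C(=O)c2ccccc2)c1O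
F6 | step 3 | (4R,5R)-4,5-dicyclohexyl-2-(propan-2-yloxy)-1,3,2-dioxaborolane | CC(C)OB1O[C@H](C2CCCCC2)[C@@H](C2CCCCC2)O1
F7 | step 3 | (4R,5R)-4,5-dicyclohexyl-2-[2,4,6-tris(methoxymethoxy)phenyl]-1,3,2-dioxaborolane | COCOc1cc(OCOC)c(B2O[C@H](C3CCCCC3)[C@@H](C3CCCCC3)O2)c(OCOC)c1
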